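**Retrosynthetic overview** (rings: A = methylcyclopentane, B = cyclooctene, C = cyclohexanol, D = isopropylcyclopentane)
1. 33 ⇐ methyl ester 32 ⇐ diene 30: the tertiary allylic C–O bond is made on the finished carbon skeleton by Markovnikov hydration of the ring B/C 1,3-diene (key step).
2. 30 ⇐ 29 ⇐ 28: ring B is closed last by ring-closing metathesis (then diimide); 28 ⇐ alkenyl iodide 9 (ring A) + enol triflate 25 (rings C and D) by Negishi coupling.
3. 9 ⇐ (R)-β-citronellene 1: ozonolysis, cross-metathesis, Corey–Fuchs homologation, zirconocene enyne cyclisation (ring A).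
4. 25 ⇐ methyl 2-oxocyclopentanecarboxylate 10 (ring D): isopropylation, asymmetric Robinson annulation (ring C), face-selective hydrogenation (trans C/D fusion), iridium-catalysed crotylation.
5. Order of ring formation: D (bought) → C → A (separate branch) → B.

Assumption: where a chiral catalyst or ligand is named, the enantiomer (or pseudo-enantiomer) that gives the configuration written in the product SMILES is meant; the sense of induction is assigned by analogy and would be checked on the first intermediate.

**Route**

Step 1
Reactants: 1 (R)-β-citronellene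
Product: 2 (4R)-4-methylhex-5-enal
Conditions: O3 (1.0 equiv), CH2Cl2, −78 °C; then PPh3, −78 → 23 °C
Reagents that add atoms: ozone, [O-][O+]=O
Why: Ozonolysis with reductive work-up: ozone reacts much faster with the electron-rich trisubstituted alkene than with the vinyl group, and the existing stereocentre (the future ring A methyl carbon) is not touched.

Step 2
Reactants: 2 (4R)-4-methylhex-5-enal; 3 allyl methyl ether (4 equiv)
Product: 4 (4R,5E)-7-methoxy-4-methylhept-5-enal
Conditions: second-generation Hoveyda–Grubbs catalyst RuCl2(H2IMes)(=CH-C6H4-2-OiPr) (3 mol %), CH2Cl2, 40 °C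
Reagents that add atoms: none
Why: Olefin cross-metathesis of the α-branched terminal alkene with an excess of the unhindered allyl ether gives the E-alkene under thermodynamic control, and the ruthenium carbene tolerates the aldehyde.

Step 3
Reactants: 4 (4R,5E)-7-methoxy-4-methylhept-5-enal
Product: 5 (5R,6E)-1,1-dibromo-8-methoxy-5-methylocta-1,6-diene
Conditions: CBr4, PPh3, CH2Cl2, 0 °C
Reagents that add atoms: carbon tetrabromide, BrC(Br)(Br)Br
Why: First stage of the Corey–Fuchs reaction (Wittig-type dibromo-olefination of the aldehyde) under neutral conditions that leave the allyl ether and the stereocentre alone.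

Step 4
Reactants: 5 (5R,6E)-1,1-dibromo-8-methoxy-5-methylocta-1,6-diene
Product: 7 (6R,7E)-9-methoxy-6-methylnon-7-en-2-yne, via lithium acetylide 6 (not isolated)
Conditions: n-BuLi (2.1 equiv), THF, −78 °C; then MeI, −78 → 0 °C
Reagents that add atoms: iodomethane, CI
Why: Second stage of the Corey–Fuchs alkyne synthesis (Br/Li exchange, carbenoid rearrangement, deprotonation) followed by C-methylation of the acetylide; at −78 °C the allylic methyl ether is not metallated.

Step 5
Reactants: 7 (6R,7E)-9-methoxy-6-methylnon-7-en-2-yne
Product: 9 (2S,3R)-1-[(1Z)-1-iodoethylidene]-3-methyl-2-vinylcyclopentane, via alkenylzirconocene methoxide 8 (not isolated)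
Conditions: Cp2ZrCl2, n-BuLi (2 equiv), THF, −78 → 23 °C; then I2, 0 °C
Reagents that add atoms: iodine, II
Why: Negishi-type zirconocene enyne cyclisation: alkyne and alkene couple on zirconocene to a zirconacyclopentene with the allylic methyl pseudo-equatorial (new ring CH trans to methyl), β-methoxide elimination unveils the vinyl group, and the syn carbometallation places zirconium, then iodine with retention, cis to the ring CH (Z alkene).

Step 6
Reactants: 10 methyl 2-oxocyclopentane-1-carboxylate; 11 2-iodopropane
Product: 13 methyl 2-oxo-3-(propan-2-yl)cyclopentane-1-carboxylate (stereoisomer mixture), via dilithium dianion 12 (not isolated)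
Conditions: LiN(iPr)2 (2.2 equiv), THF, 0 °C; then 2-iodopropane, 0 → 23 °C; 1 M HCl work-up
Reagents that add atoms: none
Why: γ-Alkylation of a β-keto ester dianion: the more basic α'-carbanion reacts with the secondary iodide, and the new centre is left uncontrolled because it is erased in step 8.

Step 7
Reactants: 13 methyl 2-oxo-3-(propan-2-yl)cyclopentane-1-carboxylate; 14 methyl vinyl ketone
Product: 15 methyl (1S)-2-oxo-1-(3-oxobutyl)-3-(propan-2-yl)cyclopentane-1-carboxylate (both C-3 epimers)
Conditions: 9-O-(9-phenanthryl)cupreine (10 mol %), CH2Cl2, 23 °C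
Reagents that add atoms: none
Why: Cinchona-alkaloid-catalysed Michael addition of a cyclic β-keto ester to an enone: the quinuclidine deprotonates the keto ester while the phenol OH activates the enone, so one enolate face is alkylated and the quaternary (S)-centre is set whatever the configuration of the isopropyl-bearing carbon.

Step 8
Reactants: 15 methyl (1S)-2-oxo-1-(3-oxobutyl)-3-(propan-2-yl)cyclopentane-1-carboxylate
Product: 17 dioxolane of the bicyclic keto ester with a tetrasubstituted ring-fusion alkene, via bicyclic enone 16 (not isolated)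
Conditions: p-TsOH·H2O (10 mol %), toluene, reflux (Dean–Stark); then ethylene glycol (5 equiv), reflux
Reagents that add atoms: ethylene glycol, OCCO
Why: Acid-catalysed Robinson annulation (aldol condensation of the methyl ketone onto the ring ketone) followed by ketalisation, in which the dienol-ether intermediate is protonated at the α-carbon so that the double bond moves to the tetrasubstituted position between the ring-fusion and isopropyl carbons (as Δ4-3-ketosteroids give Δ5-ketals), which erases the undefined isopropyl-bearing centre.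

Step 9
Reactants: 17 dioxolane of the bicyclic keto ester with a tetrasubstituted ring-fusion alkene
Product: 19 methyl (3R,3aS,7aS)-5-oxo-3-(propan-2-yl)octahydro-7aH-indene-7a-carboxylate, via saturated ketal 18 (not isolated)
Conditions: H2 (60 bar), PtO2, EtOAc, 40 °C; filter; then 1 M HCl, THF, 23 °C
Reagents that add atoms: water, O
Why: Heterogeneous catalytic hydrogenation adds both hydrogens syn from the face opposite the angular ester (as Δ14-steroids give 14α products), which sets the trans ring fusion and the isopropyl-bearing centre (isopropyl cis to the ester) in one event; dilute acid then hydrolyses the dioxolane.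

Step 10
Reactants: 19 methyl (3R,3aS,7aS)-5-oxo-3-(propan-2-yl)octahydro-7aH-indene-7a-carboxylate
Product: 20 trimethylsilyl enol ether of 19 (C=C away from the ring fusion)
Conditions: TMSOTf, Et3N, CH2Cl2, 0 °C
Reagents that add atoms: trimethylsilyl trifluoromethanesulfonate, C[Si](C)(C)OS(=O)(=O)C(F)(F)F
Why: Soft enolisation and O-silylation; in the trans-fused ketone the enol ether forms away from the ring fusion (as 5α-3-ketosteroids give Δ2-enol derivatives), which marks the carbon that has to carry the side chain.

Step 11
Reactants: 21 (2E)-but-2-en-1-ol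
Product: 22 (2E)-but-2-en-1-yl methyl carbonate
Conditions: ClCO2Me, pyridine, CH2Cl2, 0 °C
Reagents that add atoms: methyl chloroformate, COC(=O)Cl
Why: O-Acylation of the primary allylic alcohol gives the allylic carbonate needed as the allyl-iridium precursor, with the E geometry unchanged.

Step 12
Reactants: 20 trimethylsilyl enol ether of 19; 22 (2E)-but-2-en-1-yl methyl carbonate
Product: 23 methyl (3R,3aS,6R,7aS)-6-[(2S)-but-3-en-2-yl]-5-oxo-3-(propan-2-yl)octahydro-7aH-indene-7a-carboxylate
Conditions: [Ir(cod)Cl]2 (2 mol %), (Ra,R,R)-binaphthol-derived N,N-bis(1-phenylethyl)phosphoramidite (4 mol %), ZnF2 (0.6 equiv), CsF (10 mol %), DME, 50 °C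
Reagents that add atoms: none
Why: Iridium-catalysed branched-selective allylic alkylation of a fluoride-activated silyl enol ether: the enolate attacks the substituted allyl terminus with the ligand setting the (S) side-chain centre, and it is attacked on the face opposite the axial angular ester (as 3-keto-5α-steroids alkylate at C-2 anti to the angular methyl), so the side chain is equatorial, which is also the epimer favoured by equilibration of this α-centre.

Step 13
Reactants: 23 methyl (3R,3aS,6R,7aS)-6-[(2S)-but-3-en-2-yl]-5-oxo-3-(propan-2-yl)octahydro-7aH-indene-7a-carboxylate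
Product: 25 enol triflate of 23 with the C=C toward the ring fusion, via potassium enolate 24 (not isolated)
Conditions: KN(SiMe3)2, THF, −78 °C; then PhNTf2, −78 → 0 °C
Reagents that add atoms: N-phenylbis(trifluoromethanesulfonimide), O=S(=O)(N(c1ccccc1)S(=O)(=O)C(F)(F)F)C(F)(F)F
Why: Kinetic deprotonation at the less substituted α-carbon (CH2 rather than the branched CH) and O-triflation of the enolate give the enol triflate regioselectively without touching any stereocentre.

Step 14
Reactants: 9 (2S,3R)-1-[(1Z)-1-iodoethylidene]-3-methyl-2-vinylcyclopentane; 25 enol triflate of 23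
Product: 28 coupled tetraene ester (ring A joined to rings C and D), via alkenyllithium 26 (not isolated), via alkenylzinc chloride 27 (not isolated)
Conditions: t-BuLi (2.1 equiv), Et2O, −78 °C; ZnCl2, THF, −78 → 0 °C; then 25, Pd(OAc)2 (5 mol %), SPhos (10 mol %), THF, 50 °C
Reagents that add atoms: none
Why: Negishi cross-coupling: iodine–lithium exchange at −78 °C and transmetallation to zinc keep the alkene geometry, and the palladium/biarylphosphine catalyst joins the two hindered sp2 carbons with retention, so the ring C carbon ends cis to the ring A CH across the tetrasubstituted alkene.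

Step 15
Reactants: 28 coupled tetraene ester
Product: 29 tetracyclic triene ester
Conditions: second-generation Hoveyda–Grubbs catalyst RuCl2(H2IMes)(=CH-C6H4-2-OiPr) (10 mol %), toluene (2 mM), 80 °C
Reagents that add atoms: none
Why: Ring-closing metathesis of the two vinyl groups, which are held close by the Z tetrasubstituted alkene and ring C, gives the cis-cyclooctene of ring B with loss of ethene; the tri- and tetrasubstituted alkenes of the diene do not engage the ruthenium carbene.

Step 16
Reactants: 29 tetracyclic triene ester
Product: 30 tetracyclic 1,3-diene ester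
Conditions: 2-nitrobenzenesulfonylhydrazide, Et3N, CH2Cl2, 23 °C
Reagents that add atoms: none
Why: Diimide reduction (concerted syn transfer of two hydrogens) is strongly selective for the unhindered cis-disubstituted alkene over the hindered tri- and tetrasubstituted alkenes of the diene and cannot isomerise the diene.

Step 17
Reactants: 30 tetracyclic 1,3-diene ester
Product: 32 sesterfisheric acid methyl ester, via hydroperoxide 31 (not isolated)
Conditions: Mn(dpm)3 (dpm = 2,2,6,6-tetramethylheptane-3,5-dionate, 20 mol %), PhSiH3 (2.5 equiv), O2 (1 atm), iPrOH–CH2Cl2, 0 °C; then PPh3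
Reagents that add atoms: dioxygen, O=O
Why: Proposed new method: Mukaiyama-type metal-hydride hydrogen-atom-transfer hydration, so far a reaction of isolated alkenes, is applied to a ring-embedded, fully substituted 1,3-diene to give a tertiary allylic alcohol by 1,2-Markovnikov addition; the manganese hydride formed from Mn(dpm)3 and PhSiH3 gives H• to the only CH terminus of the diene (in ring C), the resulting tertiary allyl radical is trapped by O2 at its six-membered-ring terminus because the sp2→sp3 change is favoured in a cyclohexane and disfavoured in a cyclopentane (the C=C stays exocyclic to ring A), attack is axial on the face that carries only 1,3-diaxial hydrogens and is anti to the axial H on the neighbouring B/C ring-fusion carbon, which sets the trans B/C junction, and PPh3 reduces the hydroperoxide; the closest known reactions are the Mukaiyama hydration of isolated alkenes and the manganese-catalysed α-hydroxylation of enones (conjugate H• transfer, then O2 capture).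

Step 18
Reactants: 32 sesterfisheric acid methyl ester
Product: 33 sesterfisheric acid
Conditions: NaSEt (5 equiv), DMF, 100 °C; then 0.5 M HCl to pH 4, 0 °C
Reagents that add atoms: none
Why: SN2 demethylation of the hindered methyl ester by thiolate (attack at the methyl carbon) does not depend on access to the neopentyl-type acyl carbon and leaves the tertiary allylic alcohol (as its alkoxide) and the tetrasubstituted alkene untouched.

**Compound list**

1 | (R)-β-citronellene [(3R)-3,7-dimethylocta-1,6-diene] | C=C[C@H](C)CCC=C(C)C | starting material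
2 | (4R)-4-methylhex-5-enal | O=CCC[C@@H](C)C=C | intermediate
3 | allyl methyl ether (3-methoxyprop-1-ene) | C=CCOC | starting material
4 | (4R,5E)-7-methoxy-4-methylhept-5-enal | O=CCC[C@@H](C)/C=C/COC | intermediate
5 | (5R,6E)-1,1-dibromo-8-methoxy-5-methylocta-1,6-diene | BrC(Br)=CCC[C@@H](C)/C=C/COC | intermediate
6 | lithium acetylide [(5R,6E)-8-methoxy-5-methyloct-6-en-1-yn-1-yl]lithium | [Li]C#CCC[C@@H](C)/C=C/COC | intermediate (not isolated)
7 | (6R,7E)-9-methoxy-6-methylnon-7-en-2-yne | CC#CCC[C@@H](C)/C=C/COC | intermediate
8 | alkenylzirconocene methoxide Cp2Zr(OMe)[(1Z)-1-((2S,3R)-3-methyl-2-vinylcyclopentylidene)ethyl] | C/C(=C1\CC[C@@H](C)[C@@H]1C=C)[Zr](OC)(C2C=CC=C2)C3C=CC=C3 | intermediate (not isolated)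
9 | (2S,3R)-1-[(1Z)-1-iodoethylidene]-3-methyl-2-vinylcyclopentane | C/C(I)=C1\CC[C@@H](C)[C@@H]1C=C | intermediate
10 | methyl 2-oxocyclopentane-1-carboxylate | COC(=O)C1CCCC1=O | starting material
11 | 2-iodopropane | CC(C)I | starting material
12 | dilithium dianion of 10 (enolate oxygen plus C-3 carbanion) | COC(=O)C1=C([O-])[CH-]CC1.[Li+].[Li+] | intermediate (not isolated)
13 | methyl 2-oxo-3-(propan-2-yl)cyclopentane-1-carboxylate (stereoisomer mixture) | COC(=O)C1CCC(C(C)C)C1=O | intermediate
14 | methyl vinyl ketone (but-3-en-2-one) | C=CC(C)=O | starting material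
15 | methyl (1S)-2-oxo-1-(3-oxobutyl)-3-(propan-2-yl)cyclopentane-1-carboxylate (both C-3 epimers) | CC(=O)CC[C@@]1(C(=O)OC)CCC(C(C)C)C1=O | intermediate
16 | methyl (7aS)-5-oxo-3-(propan-2-yl)-1,2,3,5,6,7-hexahydro-7aH-indene-7a-carboxylate (both C-3 epimers) | O=C1CC[C@@]2(C(=O)OC)CCC(C(C)C)C2=C1 | intermediate (not isolated)
17 | methyl (7a'S)-3'-(propan-2-yl)-1',2',4',6',7',7a'-hexahydrospiro[1,3-dioxolane-2,5'-indene]-7a'-carboxylate | COC(=O)[C@]12CCC(C(C)C)=C1CC1(OCCO1)CC2 | intermediate
18 | methyl (3'R,3a'S,7a'S)-3'-(propan-2-yl)octahydrospiro[1,3-dioxolane-2,5'-indene]-7a'-carboxylate | COC(=O)[C@]12CC[C@H](C(C)C)[C@@H]1CC1(OCCO1)CC2 | intermediate (not isolated)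
19 | methyl (3R,3aS,7aS)-5-oxo-3-(propan-2-yl)octahydro-7aH-indene-7a-carboxylate | O=C1CC[C@@]2(C(=O)OC)CC[C@H](C(C)C)[C@@H]2C1 | intermediate
20 | methyl (3R,3aS,7aS)-3-(propan-2-yl)-5-[(trimethylsilyl)oxy]-1,2,3,3a,4,7-hexahydro-7aH-indene-7a-carboxylate | C[Si](C)(C)OC1=CC[C@@]2(C(=O)OC)CC[C@H](C(C)C)[C@@H]2C1 | intermediate
21 | (2E)-but-2-en-1-ol (crotyl alcohol) | C/C=C/CO | starting material
22 | (2E)-but-2-en-1-yl methyl carbonate | C/C=C/COC(=O)OC | intermediate
23 | methyl (3R,3aS,6R,7aS)-6-[(2S)-but-3-en-2-yl]-5-oxo-3-(propan-2-yl)octahydro-7aH-indene-7a-carboxylate | C=C[C@H](C)[C@H]1C[C@@]2(C(=O)OC)CC[C@H](C(C)C)[C@@H]2CC1=O | intermediate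
24 | potassium enolate of 23 (enolate C=C toward the ring fusion) | C=C[C@H](C)[C@H]1C[C@@]2(C(=O)OC)CC[C@H](C(C)C)[C@@H]2C=C1[O-].[K+] | intermediate (not isolated)
25 | methyl (3R,3aR,6R,7aS)-6-[(2S)-but-3-en-2-yl]-3-(propan-2-yl)-5-{[(trifluoromethyl)sulfonyl]oxy}-1,2,3,3a,6,7-hexahydro-7aH-indene-7a-carboxylate | C=C[C@H](C)[C@H]1C[C@@]2(C(=O)OC)CC[C@H](C(C)C)[C@@H]2C=C1OS(=O)(=O)C(F)(F)F | intermediate
26 | alkenyllithium from 9 (Li in place of I, geometry retained) | C/C([Li])=C1\CC[C@@H](C)[C@@H]1C=C | intermediate (not isolated)
27 | alkenylzinc chloride from 26 (ZnCl in place of Li, geometry retained) | C/C([Zn]Cl)=C1\CC[C@@H](C)[C@@H]1C=C | intermediate (not isolated)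
28 | methyl (3R,3aR,6R,7aS)-6-[(2S)-but-3-en-2-yl]-5-{(1Z)-1-[(2S,3R)-3-methyl-2-vinylcyclopentylidene]ethyl}-3-(propan-2-yl)-1,2,3,3a,6,7-hexahydro-7aH-indene-7a-carboxylate | C/C(=C1\CC[C@@H](C)[C@@H]1C=C)C2=C[C@H]3[C@@H](C(C)C)CC[C@]3(C(=O)OC)C[C@@H]2[C@@H](C)C=C | intermediate
29 | tetracyclic triene ester: methyl ester of the 5-8-6-5 skeleton with the ring A/B C(CH3)=C alkene, a cis CH=CH in ring B and a ring C C=CH alkene at the future carbinol carbon | C/C1=C2\CC[C@@H](C)[C@@H]2/C=C\[C@H](C)[C@H]2C[C@@]3(C(=O)OC)CC[C@H](C(C)C)[C@@H]3C=C12 | intermediate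
30 | tetracyclic 1,3-diene ester: 29 with the ring B CH=CH reduced to CH2CH2 | C/C1=C2\CC[C@@H](C)[C@@H]2CC[C@H](C)[C@H]2C[C@@]3(C(=O)OC)CC[C@H](C(C)C)[C@@H]3C=C12 | intermediate
31 | tertiary allylic hydroperoxide: 32 with OOH in place of OH | C/C1=C2\CC[C@@H](C)[C@@H]2CC[C@H](C)[C@H]2C[C@@]3(C(=O)OC)CC[C@H](C(C)C)[C@@H]3C[C@]12OO | intermediate (not isolated)
32 | sesterfisheric acid methyl ester | C/C1=C2\CC[C@@H](C)[C@@H]2CC[C@H](C)[C@H]2C[C@@]3(C(=O)OC)CC[C@H](C(C)C)[C@@H]3C[C@]12O | intermediate
33 | sesterfisheric acid | C/C1=C2\CC[C@@H](C)[C@@H]2CC[C@H](C)[C@H]2C[C@@]3(C(=O)O)CC[C@H](C(C)C)[C@@H]3C[C@]12O | target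

**Step count and risk**

Total steps: 18. Longest linear sequence: 12 (steps 6–10 and 12–18, from 10).

The three steps most likely to fail:

Step 17 (the proposed hydration). The regiochemistry of O2 capture by the allyl radical and the axial selectivity have no direct precedent, and simple reduction of the diene can compete. The fallback uses known chemistry and forms the carbinol by C–C addition instead. It sets out from ketone 23 and iodide 9. Iodide 9 is converted into alkenyllithium 26 (t-BuLi, Et2O, −78 °C), which adds to ketone 23 along the equatorial trajectory to give the axial alcohol, the bis-vinyl tertiary alcohol F1. Ring-closing metathesis of F1 (the ruthenium catalyst of step 15, toluene, 80 °C) gives the ring-B-unsaturated hydroxy ester F2. Hydrogenation of its cis CH=CH (H2, RhCl(PPh3)3, benzene) gives 32, where the route is rejoined; steps 13 to 17 are then not needed.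

Step 14 (Negishi coupling). A tetrasubstituted alkenylzinc has to be joined to a hindered cyclohexenyl triflate. The fallback reverses the polarity of the union. It sets out from enol triflate 25, which is borylated (B2pin2, PdCl2(PPh3)2, PPh3, KOPh, toluene, 50 °C) to the alkenyl pinacol boronate F3. Suzuki–Miyaura coupling of F3 with iodide 9 (Pd(OAc)2, SPhos, K3PO4, THF–H2O, 60 °C) returns to 28 without t-BuLi or the hindered zinc reagent.

Step 12 (iridium-catalysed crotylation). A hindered bicyclic silyl enol ether and a crotyl electrophile must give the branched product with two new centres. The fallback replaces the catalytic substitution by a sigmatropic rearrangement. It sets out from ketone 19, which is converted (HC(OMe)3, MeOH, cat. TsOH) into the dimethyl ketal F4. Heating F4 with (2E)-but-2-en-1-ol 21 and catalytic propionic acid (xylene, 140 °C) gives by exchange and loss of methanol the (E)-crotyl enol ether F5 (not isolated). F5 undergoes Claisen rearrangement through a chair transition state on the face away from the angular ester, which gives the same (S) side-chain centre and equatorial ring centre, and so returns to 23.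

Further compounds
F1 | step 17 | bis-vinyl tertiary alcohol (adduct of alkenyllithium 26 and ketone 23, axial OH) | C/C(=C1\CC[C@@H](C)[C@@H]1C=C)[C@@]2(O)C[C@H]3[C@@H](C(C)C)CC[C@]3(C(=O)OC)C[C@@H]2[C@@H](C)C=C
F2 | step 17 | ring-B-unsaturated hydroxy ester (32 with a cis CH=CH in ring B) | C/C1=C2\CC[C@@H](C)[C@@H]2/C=C\[C@H](C)[C@H]2C[C@@]3(C(=O)OC)CC[C@H](C(C)C)[C@@H]3C[C@]12O
F3 | step 14 | alkenyl pinacol boronate (25 with Bpin in place of OTf) | C=C[C@H](C)[C@H]1C[C@@]2(C(=O)OC)CC[C@H](C(C)C)[C@@H]2C=C1B3OC(C)(C)C(C)(C)O3
F4 | step 12 | dimethyl ketal of 19 | COC1(OC)CC[C@@]2(C(=O)OC)CC[C@H](C(C)C)[C@@H]2C1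
F5 | step 12 | (E)-crotyl enol ether of 19 (C=C away from the ring fusion) | C/C=C/COC1=CC[C@@]2(C(=O)OC)CC[C@H](C(C)C)[C@@H]2C1
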